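**Plan**

- Retrosynthesis: the two O–Si bonds are cut first, then the C2–C3 bond of ring C (carbenoid C–H insertion), then the C=N2 bond on the acetyl carbon (diazo transfer), the ArO–CH2Ar ether bond (Mitsunobu), and last the aryl C–geranyl bond (C-alkylation).
- Enabling feature: C2 of ring C is bonded to the ring oxygen O1 and to the dimethoxyphenyl ring B, so in the open form its C–H bonds are ether-activated and benzylic. C2 lies 1,6 to C3, the carbon alpha to the C4 ketone, so a keto-carbenoid at C3 can insert there and close ring C.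
- Forward: ring A is bought as phloroacetophenone and geranylated at carbon. The three hydroxyls are then capped in their order of reactivity (para, open ortho, flanked ortho). The acetyl group becomes the diazoketone, ring C closes, and the silyl groups come off.
- Stereochemistry: the single stereocentre C2 (S) is set during ring closure by a chiral Rh(II) carboxylate. The E-alkene comes from geranyl bromide and is not touched.

Key step: step 6

Abbreviations: geranyl = (2E)-3,7-dimethylocta-2,6-dien-1-yl; TBS = tert-butyldimethylsilyl. Ring A locants of compound 3 are kept for 4–9.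

Catalyst: the enantiomer of Rh2(PTTL)4 that delivers the 2S product is the one used.

**Route**

Step 1
Reactants: 1 2',4',6'-trihydroxyacetophenone; 2 geranyl bromide
Product: 3 1-[3-geranyl-2,4,6-trihydroxyphenyl]ethanone
Conditions: DBU, THF, 0 °C to rt, 1 in excess
Reagents that add atoms: none
Why: The ambident phloroglucinol-type phenoxide is alkylated at ring carbon by the allylic bromide in an SN2 reaction (nuclear C-alkylation of an acylphloroglucinol); C3 and C5 are equivalent so only one C-isomer can form, the E-alkene is not involved, and the excess of 1 limits dialkylation.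

Step 2
Reactants: 3 1-[3-geranyl-2,4,6-trihydroxyphenyl]ethanone
Product: 4 1-[4-(tert-butyldimethylsilyloxy)-3-geranyl-2,6-dihydroxyphenyl]ethanone
Conditions: TBSCl (1.0 equiv), imidazole, CH2Cl2–DMF, −20 to 0 °C
Reagents that add atoms: tert-butyldimethylsilyl chloride, CC(C)(C)[Si](C)(C)Cl
Why: The 4-hydroxyl, para to the acetyl group, is the most acidic and takes no part in the hydrogen bond to the carbonyl oxygen, so one equivalent of silyl chloride should react there first (regioselective phenol silylation).

Step 3
Reactants: 4 1-[4-(tert-butyldimethylsilyloxy)-3-geranyl-2,6-dihydroxyphenyl]ethanone; 5 3,4-dimethoxybenzyl alcohol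
Product: 6 1-[4-(tert-butyldimethylsilyloxy)-6-(3,4-dimethoxybenzyloxy)-3-geranyl-2-hydroxyphenyl]ethanone
Conditions: PPh3, DIAD, THF, 0 °C to rt
Reagents that add atoms: none
Why: Mitsunobu etherification works under neutral conditions that spare the aryl silyl ether, and of the two ortho hydroxyls the one at C6 is open while the C2 hydroxyl is wedged between the geranyl and acetyl groups and holds the hydrogen bond, the same bias that leaves the flanked hydroxyl free in partial alkylations of C-alkylphloroacetophenones.

Step 4
Reactants: 6 1-[4-(tert-butyldimethylsilyloxy)-6-(3,4-dimethoxybenzyloxy)-3-geranyl-2-hydroxyphenyl]ethanone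
Product: 7 1-[2,4-bis(tert-butyldimethylsilyloxy)-6-(3,4-dimethoxybenzyloxy)-3-geranylphenyl]ethanone
Conditions: TBSOTf, 2,6-lutidine, CH2Cl2, −78 to 0 °C
Reagents that add atoms: tert-butyldimethylsilyl trifluoromethanesulfonate, CC(C)(C)[Si](C)(C)OS(=O)(=O)C(F)(F)F
Why: The last hydroxyl is chelated and hindered and therefore needs the silyl triflate, while the hindered pyridine base at low temperature keeps the medium non-acidic for the dimethoxybenzyl ether (silylation of a hindered phenol).

Step 5
Reactants: 7 1-[2,4-bis(tert-butyldimethylsilyloxy)-6-(3,4-dimethoxybenzyloxy)-3-geranylphenyl]ethanone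
Product: 9 2-diazo-1-[2,4-bis(tert-butyldimethylsilyloxy)-6-(3,4-dimethoxybenzyloxy)-3-geranylphenyl]ethanone, via trifluoroacetyl ketone 8 (not isolated)
Conditions: LiHMDS, THF, −78 °C; CF3CO2CH2CF3; cold dilute HCl work-up; then MsN3, Et3N, H2O, MeCN, rt
Reagents that add atoms: methanesulfonyl azide, CS(=O)(=O)N=[N+]=[N-]
Why: Claisen-type trifluoroacetylation of the lithium enolate activates the methyl group, and the resulting 1,3-diketone accepts the diazo group from the sulfonyl azide with loss of the trifluoroacetyl group (detrifluoroacetylative Danheiser diazo transfer, established for aryl methyl ketones), under conditions to which the aryl silyl ethers, the benzyl ether and the alkenes are inert.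

Step 6
Reactants: 9 2-diazo-1-[2,4-bis(tert-butyldimethylsilyloxy)-6-(3,4-dimethoxybenzyloxy)-3-geranylphenyl]ethanone
Product: 10 (2S)-5,7-bis(tert-butyldimethylsilyloxy)-2-(3,4-dimethoxyphenyl)-6-geranylchroman-4-one
Conditions: Rh2(PTTL)4 (2 mol %, whichever enantiomer gives (2S)-10), CH2Cl2, 4 Å MS, 0 °C, slow addition of 9
Reagents that add atoms: none
Why: Rh(II) binds the diazo carbon of 9, dinitrogen leaves, and the electrophilic keto-carbenoid inserts into a benzylic C–H bond of the ortho OCH2Ar group through a concerted, hydride-transfer-like three-centre transition state, which forms the C2–C3 bond. The closest known reaction type is the Rh(II) carboxylate-catalysed intramolecular C–H insertion of ortho-alkoxyaryl alpha-diazoketones to chroman-4-ones, including its enantioselective variant with chiral carboxylates. Ring C closes as a six-membered ring by 1,6-insertion, the only insertion mode available because the atom in the 1,5 position is the ether oxygen and carries no hydrogen. The C2 stereocentre is under catalyst control: the chiral N-phthaloyl-tert-leucinate ligands of Rh2(PTTL)4 distinguish the two enantiotopic benzylic hydrogens. The step requires insertion to outrun oxonium-ylide formation with 1,2-benzyl shift, Buchner addition to ring B and attack on the geranyl alkenes; the C–H bond is doubly activated (alpha-oxygen, electron-rich aryl), the two ortho substituents twist the acyl group out of the arene plane so that the carbenoid carbon sits over the OCH2 hydrogens and away from the in-plane ether lone pair, the silyl ether oxygens are poor donors without reachable C–H bonds, and the geranyl group is meta to the acyl carbon where no small ring can close. Slow addition at high dilution suppresses carbene dimerisation and intermolecular cyclopropanation.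

Step 7
Reactants: 10 (2S)-5,7-bis(tert-butyldimethylsilyloxy)-2-(3,4-dimethoxyphenyl)-6-geranylchroman-4-one
Product: 11 (2S)-2-(3,4-dimethoxyphenyl)-6-geranyl-5,7-dihydroxychroman-4-one
Conditions: TBAF, AcOH, THF, 0 °C to rt
Reagents that add atoms: none
Why: Fluoride cleaves both aryl O–Si bonds while acetic acid keeps the medium too weakly basic for retro-oxa-Michael opening to the chalcone, so the C2 configuration should be retained (buffered fluoride desilylation).

**Compound list**

1 | 2',4',6'-trihydroxyacetophenone | CC(=O)c1c(O)cc(O)cc1O | starting material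
2 | geranyl bromide | CC(C)=CCC/C(C)=C/CBr | starting material
3 | 1-[3-geranyl-2,4,6-trihydroxyphenyl]ethanone | CC(=O)c1c(O)cc(O)c(C/C=C(\C)CCC=C(C)C)c1O | intermediate
4 | 1-[4-(tert-butyldimethylsilyloxy)-3-geranyl-2,6-dihydroxyphenyl]ethanone | CC(=O)c1c(O)cc(O[Si](C)(C)C(C)(C)C)c(C/C=C(\C)CCC=C(C)C)c1O | intermediate
5 | 3,4-dimethoxybenzyl alcohol | COc1ccc(CO)cc1OC | starting material
6 | 1-[4-(tert-butyldimethylsilyloxy)-6-(3,4-dimethoxybenzyloxy)-3-geranyl-2-hydroxyphenyl]ethanone | CC(=O)c1c(OCc2ccc(OC)c(OC)c2)cc(O[Si](C)(C)C(C)(C)C)c(C/C=C(\C)CCC=C(C)C)c1O | intermediate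
7 | 1-[2,4-bis(tert-butyldimethylsilyloxy)-6-(3,4-dimethoxybenzyloxy)-3-geranylphenyl]ethanone | CC(=O)c1c(OCc2ccc(OC)c(OC)c2)cc(O[Si](C)(C)C(C)(C)C)c(C/C=C(\C)CCC=C(C)C)c1O[Si](C)(C)C(C)(C)C | intermediate
8 | 1-[2,4-bis(tert-butyldimethylsilyloxy)-6-(3,4-dimethoxybenzyloxy)-3-geranylphenyl]-4,4,4-trifluorobutane-1,3-dione | O=C(CC(=O)C(F)(F)F)c1c(OCc2ccc(OC)c(OC)c2)cc(O[Si](C)(C)C(C)(C)C)c(C/C=C(\C)CCC=C(C)C)c1O[Si](C)(C)C(C)(C)C | intermediate
9 | 2-diazo-1-[2,4-bis(tert-butyldimethylsilyloxy)-6-(3,4-dimethoxybenzyloxy)-3-geranylphenyl]ethanone | [N-]=[N+]=CC(=O)c1c(OCc2ccc(OC)c(OC)c2)cc(O[Si](C)(C)C(C)(C)C)c(C/C=C(\C)CCC=C(C)C)c1O[Si](C)(C)C(C)(C)C | intermediate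
10 | (2S)-5,7-bis(tert-butyldimethylsilyloxy)-2-(3,4-dimethoxyphenyl)-6-geranylchroman-4-one | COc1ccc([C@@H]2CC(=O)c3c(cc(O[Si](C)(C)C(C)(C)C)c(C/C=C(\C)CCC=C(C)C)c3O[Si](C)(C)C(C)(C)C)O2)cc1OC | intermediate
11 | (2S)-2-(3,4-dimethoxyphenyl)-6-geranyl-5,7-dihydroxychroman-4-one | COc1ccc([C@@H]2CC(=O)c3c(cc(O)c(C/C=C(\C)CCC=C(C)C)c3O)O2)cc1OC | target

**Step count and risks**

Total steps: 7. Longest linear sequence: 7 (from 1).

Steps most likely to fail:

1. Step 6. The carbenoid may be diverted to the five-membered oxonium ylide at the benzyl ether oxygen, followed by 1,2-shift of the electron-rich benzyl group, or the catalyst may discriminate poorly between the two benzylic hydrogens. The fallback sets out from 7 and returns at 10, and forms the C2–aryl bond instead of C2–C3. Oxidative removal of the dimethoxybenzyl group with DDQ in buffered wet CH2Cl2 would give 1-[2,4-bis(tert-butyldimethylsilyloxy)-3-geranyl-6-hydroxyphenyl]ethanone F1. Condensation with N,N-dimethylformamide dimethyl acetal in toluene would give (E)-3-(dimethylamino)-1-[2,4-bis(tert-butyldimethylsilyloxy)-3-geranyl-6-hydroxyphenyl]prop-2-en-1-one F2. Mild acid (AcOH or silica) would close this with loss of dimethylamine to 5,7-bis(tert-butyldimethylsilyloxy)-6-geranylchromone F3. Base-free Rh(I)/chiral bisphosphine-catalysed 1,4-addition of (3,4-dimethoxyphenyl)boronic acid (Hayashi–Miyaura type addition to a chromone, ligand antipode chosen for 2S) would then give 10.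

2. Step 3. Site selection between the two ortho hydroxyls may be incomplete, with etherification at the flanked hydroxyl or at both. The fallback sets out from 3 and returns at 7; it also bypasses steps 2 and 4. It moves the site selection to the base-mediated partial alkylation for which the bias is precedented, and attaches the dimethoxybenzyl group last, when only one hydroxyl is left. Allyl bromide (2.2 equiv) and K2CO3 in acetone would give 1-[4,6-bis(allyloxy)-3-geranyl-2-hydroxyphenyl]ethanone F4, whose isomers, if any, are separated at this cheap stage. TBSOTf and 2,6-lutidine would give 1-[4,6-bis(allyloxy)-2-(tert-butyldimethylsilyloxy)-3-geranylphenyl]ethanone F5. Pd(PPh3)4 with morpholine would remove both allyl groups to give 1-[2-(tert-butyldimethylsilyloxy)-3-geranyl-4,6-dihydroxyphenyl]ethanone F6. TBSCl and imidazole would silylate the 4-hydroxyl, the 6-hydroxyl now being the only chelated one, to give 1-[2,4-bis(tert-butyldimethylsilyloxy)-3-geranyl-6-hydroxyphenyl]ethanone F1. Mitsunobu etherification of F1 with 5 would give 7.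

3. Step 1. O-alkylation, double C-alkylation and dearomatising gem-dialkylation may compete with mono C-alkylation. The fallback sets out from 2 and returns at 3, and replaces phenoxide alkylation by directed ortho-metalation. Phloroglucinol (Oc1cc(O)cc(O)c1) with MOMCl and NaH would give 1,3,5-tris(methoxymethoxy)benzene F7. Lithiation between two MOM ethers (n-BuLi, THF, 0 °C) and alkylation with 2 (CuI cat.) would give 2-geranyl-1,3,5-tris(methoxymethoxy)benzene F8. A second directed lithiation and acylation with N-methoxy-N-methylacetamide would give 1-[3-geranyl-2,4,6-tris(methoxymethoxy)phenyl]ethanone F9. Methanolic HCl at room temperature would remove the three MOM groups and give 3.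

Further compounds
F1 | step 6 | 1-[2,4-bis(tert-butyldimethylsilyloxy)-3-geranyl-6-hydroxyphenyl]ethanone | CC(=O)c1c(O)cc(O[Si](C)(C)C(C)(C)C)c(C/C=C(\C)CCC=C(C)C)c1O[Si](C)(C)C(C)(C)C
F2 | step 6 | (E)-3-(dimethylamino)-1-[2,4-bis(tert-butyldimethylsilyloxy)-3-geranyl-6-hydroxyphenyl]prop-2-en-1-one | CN(C)/C=C/C(=O)c1c(O)cc(O[Si](C)(C)C(C)(C)C)c(C/C=C(\C)CCC=C(C)C)c1O[Si](C)(C)C(C)(C)C
F3 | step 6 | 5,7-bis(tert-butyldimethylsilyloxy)-6-geranylchromone | O=c1ccoc2cc(O[Si](C)(C)C(C)(C)C)c(C/C=C(\C)CCC=C(C)C)c(O[Si](C)(C)C(C)(C)C)c12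
F4 | step 3 | 1-[4,6-bis(allyloxy)-3-geranyl-2-hydroxyphenyl]ethanone | CC(=O)c1c(OCC=C)cc(OCC=C)c(C/C=C(\C)CCC=C(C)C)c1O
F5 | step 3 | 1-[4,6-bis(allyloxy)-2-(tert-butyldimethylsilyloxy)-3-geranylphenyl]ethanone | CC(=O)c1c(OCC=C)cc(OCC=C)c(C/C=C(\C)CCC=C(C)C)c1O[Si](C)(C)C(C)(C)C
F6 | step 3 | 1-[2-(tert-butyldimethylsilyloxy)-3-geranyl-4,6-dihydroxyphenyl]ethanone | CC(=O)c1c(O)cc(O)c(C/C=C(\C)CCC=C(C)C)c1O[Si](C)(C)C(C)(C)C
F7 | step 1 | 1,3,5-tris(methoxymethoxy)benzene | COCOc1cc(OCOC)cc(OCOC)c1
F8 | step 1 | 2-geranyl-1,3,5-tris(methoxymethoxy)benzene | COCOc1cc(OCOC)c(C/C=C(\C)CCC=C(C)C)c(OCOC)c1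
F9 | step 1 | 1-[3-geranyl-2,4,6-tris(methoxymethoxy)phenyl]ethanone | CC(=O)c1c(OCOC)cc(OCOC)c(C/C=C(\C)CCC=C(C)C)c1OCOC
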